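**Plan**
Locants: carotenoid numbering. The primed half carries the hydroxyl: ring B has C1' (CMe2), C2' (CH2), C3' (carbinol), C4'=C5'(Me) and C6'=C7' exocyclic. Ring A is unprimed.
Feature: ring B plus C7' is two 3-methylbut-2-enoyl (C5) skeletons, C3'–C2'–C1'(Me)2 and C7'–C6'–C5'(Me)–C4'. Acyl C3' and β-carbon C1' of one are a 1,3-dielectrophile; γ-C4' and α-C6' of the dienolate of the other are a 1,3-dinucleophile. One [3+3] event therefore makes C3'–C4' and C1'–C6'.
Retrosynthesis: cut C10=C11 and C10'=C11' (two Wittig reactions on a C12 dialdehyde whose C15–C15' bond comes from a stannane homocoupling), then C7–C8 and C7'–C8' (Suzuki couplings of the ring enol triflates with one C4 alkenylboronate), then the C6'=C7' enol triflate back to a C7' ester, then the two ring bonds.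
Forward: ring B first (acylation/electrocyclisation), then the carbinol, then the retro diene by enolate triflation; the C4 boronate from propargyl alcohol; ring A triflate from safranal; each ring extended to a C14 phosphonium salt; chain joined A-C14 + C12, then + B-C14; desilylation last.
Stereochemistry: C3' (S) from asymmetric transfer hydrogenation of the ring enone; trisubstituted alkenes from syn-carboalumination and from the (E)-enynol; C14=C15 and C14'=C15' from syn-hydrostannation; C10=C11 and C10'=C11' from Wittig plus equilibration; exocyclic C6=C7 and C6'=C7' from the enolate geometry (oxygen syn to the gem-dimethyl carbon).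

Key step: step 2

Remark: the drawn exocyclic geometry (chain syn to CMe2 at both rings) is taken to be the thermodynamically preferred one, so that iodine equilibration of the polyene should converge on it; 1, 4, 12, 18 and 24 are taken as purchasable.

**Step 1**
Reactants: 1 methyl 3-methylbut-2-enoate
Product: 3 1-methoxy-3-methyl-1-(trimethylsilyloxy)buta-1,3-diene, via lithium dienolate 2 (not isolated)
Conditions: LiN(i-Pr)2, THF, −78 °C; Me3SiCl, −78 → 20 °C; distillation
Reagents that add atoms: chlorotrimethylsilane, C[Si](C)(C)Cl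
Why: γ-deprotonation of the β,β-disubstituted enoate (conjugate addition of the amide is blocked) and O-silylation of the dienolate should give the silyl ketene acetal, a standard vinylogous Mukaiyama donor.

**Step 2**
Reactants: 3 1-methoxy-3-methyl-1-(trimethylsilyloxy)buta-1,3-diene; 4 3-methylbut-2-enoyl chloride
Product: 6 methyl 2,6,6-trimethyl-4-oxocyclohex-2-ene-1-carboxylate (racemic), via acyclic keto ester 5 (not isolated)
Conditions: ZnCl2 (10 mol %), CH2Cl2, −40 → 0 °C; then DBU (1.2 equiv), 0 → 40 °C; aq. NH4Cl
Reagents that add atoms: none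
Why: Proposed new method: the Lewis-acid-activated acid chloride 4 should acylate the O-silyl dienolate 3 at its terminal (γ) CH2, a vinylogous Mukaiyama-type Claisen acylation that forms C4'–C3' and releases Me3SiCl; DBU then removes the doubly activated C4' proton of 5, and the resulting 3-oxidohexatriene C6'=C5'–C4'=C3'(O−)–C2'=C1' closes between its termini C6' and C1'. The closest known reaction types are the γ-acylation of silyl dienolates, the formal [3+3] cyclisations of 1,3-bis(silyloxy)dienes with 1,3-dielectrophiles, and the Michael/aldol annulation of mesityl oxide with acetoacetate that gives the same ring through other bonds. The six-membered ring closes by an oxyanion-accelerated 6π-disrotatory electrocyclisation, equivalent to a 6-endo-trig Michael addition of the ester α-carbon to the β,β-dimethyl enone, so the quaternary C1' is made intramolecularly. The only new stereocentre, C6' (C1 of 6), is formed racemic and uncontrolled, which is immaterial because it becomes sp2 in step 6. The step needs γ- over α-acylation (α-attack would lead to the isomeric ring with the ester next to the ketone) and C- over O-acylation; the silyl dienolate under Lewis-acid conditions reacts at its unhindered terminal carbon, and after that only C6' and C1' can close a six-membered ring. Reprotonation should give the isomer with C4'=C5' conjugated to the ketone, the stable form of this keto ester.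

**Step 3**
Reactants: 6 methyl 2,6,6-trimethyl-4-oxocyclohex-2-ene-1-carboxylate
Product: 7 methyl (4S)-4-hydroxy-2,6,6-trimethylcyclohex-2-ene-1-carboxylate (both C1 epimers)
Conditions: RuCl[(S,S)-TsDPEN](p-cymene) (1 mol %), KOt-Bu (2 mol %), i-PrOH, 25 °C
Reagents that add atoms: none
Why: Noyori asymmetric transfer hydrogenation reduces the enone carbonyl 1,2 (close precedent: the same CH=C(Me)/CH2–CMe2-flanked carbonyl of 2,6,6-trimethylcyclohex-2-ene-1,4-dione); with the alkenyl carbon in the role of the aryl group, the (S,S)-ligand is expected to give the (4S)-carbinol under catalyst control for both C1 epimers, and the enantiomeric ligand would be taken if the sense proved opposite.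

**Step 4**
Reactants: 7 methyl (4S)-4-hydroxy-2,6,6-trimethylcyclohex-2-ene-1-carboxylate
Product: 8 methyl (4S)-4-(tert-butyldimethylsilyloxy)-2,6,6-trimethylcyclohex-2-ene-1-carboxylate
Conditions: t-BuMe2SiCl, imidazole, DMF, 20 °C
Reagents that add atoms: tert-butyldimethylsilyl chloride, CC(C)(C)[Si](C)(C)Cl
Why: standard silylation of a secondary allylic alcohol, which masks the hydroxyl through the base and organometallic steps.

**Step 5**
Reactants: 8 methyl (4S)-4-(tert-butyldimethylsilyloxy)-2,6,6-trimethylcyclohex-2-ene-1-carboxylate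
Product: 9 (4S)-4-(tert-butyldimethylsilyloxy)-2,6,6-trimethylcyclohex-2-ene-1-carbaldehyde (both C1 epimers)
Conditions: i-Bu2AlH (1.1 equiv), CH2Cl2, −78 °C; aq. potassium sodium tartrate work-up; used at once
Reagents that add atoms: none
Why: low-temperature i-Bu2AlH reduction of a hindered ester should stop at the tetrahedral aluminate, which gives the aldehyde on work-up, and immediate use avoids conjugation of the β,γ-unsaturated aldehyde.

**Step 6**
Reactants: 9 (4S)-4-(tert-butyldimethylsilyloxy)-2,6,6-trimethylcyclohex-2-ene-1-carbaldehyde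
Product: 11 (E)-[(4S)-4-(tert-butyldimethylsilyloxy)-2,6,6-trimethylcyclohex-2-en-1-ylidene]methyl trifluoromethanesulfonate (OTf syn to the gem-dimethyl carbon), via potassium dienolate 10 (not isolated)
Conditions: KN(SiMe3)2, THF, −78 °C; PhNTf2, −78 → −20 °C
Reagents that add atoms: N-phenylbis(trifluoromethanesulfonimide), FC(F)(F)S(=O)(=O)N(c1ccccc1)S(=O)(=O)C(F)(F)F
Why: the single α-hydrogen (C1–H, allylic and α to CHO) is removed regiospecifically from both epimers to give one linear dienolate, and O-sulfonylation (enol triflate formation from an aldehyde enolate) fixes the retro diene; the oxygen is expected to avoid the in-plane C2 methyl and sit syn to the gem-dimethyl carbon, and −78 °C should suppress vinylogous β-elimination of silanolate.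

**Step 7**
Reactants: 12 prop-2-yn-1-ol
Product: 14 (E)-2-methyl-3-(4,4,5,5-tetramethyl-1,3,2-dioxaborolan-2-yl)prop-2-en-1-ol, via alkenylalane 13 (not isolated)
Conditions: Me3Al (3 equiv), Cp2ZrCl2 (0.25 equiv), CH2Cl2, 0 → 20 °C; then 2-isopropoxy-4,4,5,5-tetramethyl-1,3,2-dioxaborolane (1.5 equiv), −20 → 20 °C; aq. potassium sodium tartrate work-up; made once in the amount needed for steps 8 and 11
Reagents that add atoms: trimethylaluminium, C[Al](C)C; 2-isopropoxy-4,4,5,5-tetramethyl-1,3,2-dioxaborolane, CC(C)OB1OC(C)(C)C(C)(C)O1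
Why: zirconium-catalysed syn-carboalumination of the terminal alkyne (Negishi carboalumination) places methyl on the internal and aluminium on the terminal carbon, and aluminium-to-boron exchange with the alkoxyboronate proceeds with retention, so a storable (E)-alkenyl pinacolboronate is obtained that serves both ring couplings.

**Step 8**
Reactants: 11 ring B dienyl triflate; 14 (E)-alkenyl pinacolboronate (1.3 equiv)
Product: 15 (2E,4E)-4-[(4S)-4-(tert-butyldimethylsilyloxy)-2,6,6-trimethylcyclohex-2-en-1-ylidene]-2-methylbut-2-en-1-ol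
Conditions: PdCl2(dppf) (5 mol %), K3PO4 (3 equiv), THF–H2O (10:1), degassed, 20 → 40 °C, dim light
Reagents that add atoms: none
Why: Suzuki–Miyaura coupling of the enol triflate with the (E)-alkenylboronate forms C7'–C8' with retention at both sp2 carbons, and the mild phosphate base leaves the silyl ether and the free primary hydroxyl untouched.

**Step 9**
Reactants: 15 ring B C14 alcohol
Product: 17 {(2E,4E)-4-[(4S)-4-(tert-butyldimethylsilyloxy)-2,6,6-trimethylcyclohex-2-en-1-ylidene]-2-methylbut-2-enyl}triphenylphosphonium bromide, via allylic bromide 16 (not isolated)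
Conditions: CBr4, PPh3 (2.2 equiv), CH2Cl2, −20 → 20 °C
Reagents that add atoms: carbon tetrabromide, BrC(Br)(Br)Br; triphenylphosphine, c1ccccc1P(c1ccccc1)c1ccccc1
Why: Appel bromination of the primary allylic alcohol under neutral conditions, followed by quaternisation of the bromide at its unhindered primary terminus by the excess phosphine, should give the Wittig salt without exposing the allylic silyl ether to acid.

**Step 10**
Reactants: 18 safranal (2,6,6-trimethylcyclohexa-1,3-diene-1-carbaldehyde)
Product: 20 (Z)-(2,6,6-trimethylcyclohexa-2,4-dien-1-ylidene)methyl trifluoromethanesulfonate (OTf syn to the gem-dimethyl carbon), via potassium trienolate 19 (not isolated)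
Conditions: KOt-Bu, THF, −40 → 0 °C; PhNTf2, −78 → 0 °C
Reagents that add atoms: N-phenylbis(trifluoromethanesulfonimide), FC(F)(F)S(=O)(=O)N(c1ccccc1)S(=O)(=O)C(F)(F)F
Why: under equilibrating alkoxide conditions the linear, fully conjugated trienolate (loss of a ring C5 hydrogen) should prevail over the cross-conjugated methyl-derived isomer, and O-triflation of this extended enolate gives the retro trienyl triflate.

**Step 11**
Reactants: 20 ring A trienyl triflate; 14 (E)-alkenyl pinacolboronate (1.3 equiv)
Product: 21 (2E,4Z)-2-methyl-4-(2,6,6-trimethylcyclohexa-2,4-dien-1-ylidene)but-2-en-1-ol (chain syn to the gem-dimethyl carbon)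
Conditions: PdCl2(dppf) (5 mol %), K3PO4 (3 equiv), THF–H2O (10:1), degassed, 20 → 40 °C, dim light
Reagents that add atoms: none
Why: the same Suzuki–Miyaura coupling as in step 8 forms C7–C8 with retention of both alkene geometries.

**Step 12**
Reactants: 21 ring A C14 alcohol
Product: 23 [(2E,4Z)-2-methyl-4-(2,6,6-trimethylcyclohexa-2,4-dien-1-ylidene)but-2-enyl]triphenylphosphonium bromide, via allylic bromide 22 (not isolated)
Conditions: CBr4, PPh3 (2.2 equiv), CH2Cl2, −20 → 20 °C
Reagents that add atoms: carbon tetrabromide, BrC(Br)(Br)Br; triphenylphosphine, c1ccccc1P(c1ccccc1)c1ccccc1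
Why: Appel bromination and in situ quaternisation at the primary allylic terminus, as in step 9.

**Step 13**
Reactants: 24 (E)-3-methylpent-2-en-4-yn-1-ol
Product: 25 (2E,4E)-3-methyl-5-(tributylstannyl)penta-2,4-dien-1-ol
Conditions: Bu3SnH, PdCl2(PPh3)2 (2 mol %), THF, 0 °C
Reagents that add atoms: tributyltin hydride, CCCC[SnH](CCCC)CCCC
Why: palladium-catalysed syn-hydrostannation of a conjugated terminal enyne places tin on the terminal carbon and should give the (E)-dienylstannane.

**Step 14**
Reactants: 25 (2E,4E)-3-methyl-5-(tributylstannyl)penta-2,4-dien-1-ol (2 equiv)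
Product: 26 (2E,4E,6E,8E)-3,8-dimethyldeca-2,4,6,8-tetraene-1,10-diol
Conditions: CuCl (2.5 equiv), DMF, 20 °C, dark
Reagents that add atoms: none
Why: copper-mediated oxidative homocoupling of alkenylstannanes joins the two sp2 carbons (the future C15–C15') with retention of geometry and tolerates free hydroxyl groups.

**Step 15**
Reactants: 26 (2E,4E,6E,8E)-3,8-dimethyldeca-2,4,6,8-tetraene-1,10-diol
Product: 27 (2E,4E,6E,8E)-3,8-dimethyldeca-2,4,6,8-tetraenedial
Conditions: MnO2 (excess), CH2Cl2, 20 °C
Reagents that add atoms: none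
Why: MnO2 oxidises allylic alcohols selectively to the conjugated aldehydes without touching the polyene.

**Step 16**
Reactants: 23 ring A C14 phosphonium bromide; 27 C12 dialdehyde (3 equiv)
Product: 29 (2E,4E,6E,8E,10E,12E,14Z)-3,8,12-trimethyl-14-(2,6,6-trimethylcyclohexa-2,4-dien-1-ylidene)tetradeca-2,4,6,8,10,12-hexaenal, via ylide 28 (not isolated)
Conditions: 23, NaN(SiMe3)2, THF, −78 °C; added to 27, −78 → 20 °C; then I2 (cat.), hexane, daylight; excess 27 recovered
Reagents that add atoms: none
Why: Wittig olefination of a conjugated dialdehyde by a polyenyl ylide is the classical carotenoid chain assembly; excess dialdehyde enforces mono-olefination, and iodine equilibration should convert the Z isomer of the new C10=C11 bond to E.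

**Step 17**
Reactants: 17 ring B C14 phosphonium bromide; 29 C26 aldehyde
Product: 31 tert-butyldimethylsilyl ether of the target, via ylide 30 (not isolated)
Conditions: 17, NaN(SiMe3)2, THF, −78 °C; 29, −78 → 20 °C; then I2 (cat.), hexane, daylight
Reagents that add atoms: none
Why: a second Wittig olefination of the same type forms C10'=C11', and equilibration should give the all-trans chain with both exocyclic bonds in the preferred arrangement.

**Step 18**
Reactants: 31 tert-butyldimethylsilyl ether of the target
Product: 32 target (3'S)-carotenol CNP0202479.1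
Conditions: Bu4NF, THF, 0 → 20 °C; chromatography and crystallisation in dim light
Reagents that add atoms: none
Why: fluoride cleaves the silyl ether under non-acidic conditions, which spares the ionisable allylic carbinol and the polyene.

**Compound list**
1 | methyl 3-methylbut-2-enoate | COC(=O)C=C(C)C | starting material
2 | lithium 1-methoxy-3-methylbuta-1,3-dien-1-olate | [Li+].[O-]C(OC)=CC(C)=C | intermediate
3 | 1-methoxy-3-methyl-1-(trimethylsilyloxy)buta-1,3-diene | COC(O[Si](C)(C)C)=CC(C)=C | intermediate
4 | 3-methylbut-2-enoyl chloride | CC(C)=CC(Cl)=O | starting material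
5 | methyl 3,7-dimethyl-5-oxoocta-2,6-dienoate | COC(=O)C=C(C)CC(=O)C=C(C)C | intermediate
6 | methyl 2,6,6-trimethyl-4-oxocyclohex-2-ene-1-carboxylate (racemic) | COC(=O)C1C(C)=CC(=O)CC1(C)C | intermediate
7 | methyl (4S)-4-hydroxy-2,6,6-trimethylcyclohex-2-ene-1-carboxylate (C1 epimers) | COC(=O)C1C(C)=C[C@@H](O)CC1(C)C | intermediate
8 | methyl (4S)-4-(tert-butyldimethylsilyloxy)-2,6,6-trimethylcyclohex-2-ene-1-carboxylate | COC(=O)C1C(C)=C[C@@H](O[Si](C)(C)C(C)(C)C)CC1(C)C | intermediate
9 | (4S)-4-(tert-butyldimethylsilyloxy)-2,6,6-trimethylcyclohex-2-ene-1-carbaldehyde | O=CC1C(C)=C[C@@H](O[Si](C)(C)C(C)(C)C)CC1(C)C | intermediate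
10 | potassium dienolate of 9 | [K+].[O-]/C=C1/C(C)=C[C@@H](O[Si](C)(C)C(C)(C)C)CC1(C)C | intermediate
11 | (E)-[(4S)-4-(tert-butyldimethylsilyloxy)-2,6,6-trimethylcyclohex-2-en-1-ylidene]methyl trifluoromethanesulfonate | FC(F)(F)S(=O)(=O)O/C=C1/C(C)=C[C@@H](O[Si](C)(C)C(C)(C)C)CC1(C)C | intermediate
12 | prop-2-yn-1-ol | C#CCO | starting material
13 | dimethyl[(E)-3-(dimethylaluminiooxy)-2-methylprop-1-enyl]aluminium | C[Al](C)/C=C(\C)CO[Al](C)C | intermediate
14 | (E)-2-methyl-3-(4,4,5,5-tetramethyl-1,3,2-dioxaborolan-2-yl)prop-2-en-1-ol | OC/C(C)=C/B1OC(C)(C)C(C)(C)O1 | intermediate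
15 | (2E,4E)-4-[(4S)-4-(tert-butyldimethylsilyloxy)-2,6,6-trimethylcyclohex-2-en-1-ylidene]-2-methylbut-2-en-1-ol | OC/C(C)=C/C=C1/C(C)=C[C@@H](O[Si](C)(C)C(C)(C)C)CC1(C)C | intermediate
16 | allylic bromide of 15 | BrC/C(C)=C/C=C1/C(C)=C[C@@H](O[Si](C)(C)C(C)(C)C)CC1(C)C | intermediate
17 | ring B C14 triphenylphosphonium bromide | [Br-].c1ccccc1[P+](c1ccccc1)(c1ccccc1)C/C(C)=C/C=C1/C(C)=C[C@@H](O[Si](C)(C)C(C)(C)C)CC1(C)C | intermediate
18 | safranal (2,6,6-trimethylcyclohexa-1,3-diene-1-carbaldehyde) | CC1=C(C=O)C(C)(C)CC=C1 | starting material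
19 | potassium trienolate of 18 | [K+].[O-]/C=C1/C(C)=CC=CC1(C)C | intermediate
20 | (Z)-(2,6,6-trimethylcyclohexa-2,4-dien-1-ylidene)methyl trifluoromethanesulfonate | FC(F)(F)S(=O)(=O)O/C=C1/C(C)=CC=CC1(C)C | intermediate
21 | (2E,4Z)-2-methyl-4-(2,6,6-trimethylcyclohexa-2,4-dien-1-ylidene)but-2-en-1-ol | OC/C(C)=C/C=C1/C(C)=CC=CC1(C)C | intermediate
22 | allylic bromide of 21 | BrC/C(C)=C/C=C1/C(C)=CC=CC1(C)C | intermediate
23 | ring A C14 triphenylphosphonium bromide | [Br-].c1ccccc1[P+](c1ccccc1)(c1ccccc1)C/C(C)=C/C=C1/C(C)=CC=CC1(C)C | intermediate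
24 | (E)-3-methylpent-2-en-4-yn-1-ol | C#C/C(C)=C/CO | starting material
25 | (2E,4E)-3-methyl-5-(tributylstannyl)penta-2,4-dien-1-ol | CCCC[Sn](CCCC)(CCCC)/C=C/C(C)=C/CO | intermediate
26 | (2E,4E,6E,8E)-3,8-dimethyldeca-2,4,6,8-tetraene-1,10-diol | OC/C=C(C)/C=C/C=C/C(C)=C/CO | intermediate
27 | (2E,4E,6E,8E)-3,8-dimethyldeca-2,4,6,8-tetraenedial | O=C/C=C(C)/C=C/C=C/C(C)=C/C=O | intermediate
28 | ylide from 23 | C(=P(c1ccccc1)(c1ccccc1)c1ccccc1)/C(C)=C/C=C1/C(C)=CC=CC1(C)C | intermediate
29 | (2E,4E,6E,8E,10E,12E,14Z)-3,8,12-trimethyl-14-(2,6,6-trimethylcyclohexa-2,4-dien-1-ylidene)tetradeca-2,4,6,8,10,12-hexaenal | CC1=CC=CC(C)(C)\C1=C/C=C(C)/C=C/C=C(C)/C=C/C=C/C(C)=C/C=O | intermediate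
30 | ylide from 17 | C(=P(c1ccccc1)(c1ccccc1)c1ccccc1)/C(C)=C/C=C1/C(C)=C[C@@H](O[Si](C)(C)C(C)(C)C)CC1(C)C | intermediate
31 | tert-butyldimethylsilyl ether of the target | CC1=CC=CC(C)(C)\C1=C/C=C(C)/C=C/C=C(C)/C=C/C=C/C(C)=C/C=C/C(C)=C/C=C1/C(C)=C[C@@H](O[Si](C)(C)C(C)(C)C)CC1(C)C | intermediate
32 | target: ring A 2,6,6-trimethylcyclohexa-2,4-dien-1-ylidene and ring B (4S)-4-hydroxy-2,6,6-trimethylcyclohex-2-en-1-ylidene on the all-trans 3,7,12,16-tetramethyloctadeca-2,4,6,8,10,12,14,16-octaene-1,18-diylidene chain | CC1=CC=CC(C)(C)\C1=C/C=C(C)/C=C/C=C(C)/C=C/C=C/C(C)=C/C=C/C(C)=C/C=C1/C(C)=C[C@@H](O)CC1(C)C | target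

**Totals**
Total steps: 18. Longest linear sequence: 10 (steps 1–6, 8, 9, 17, 18).

**Steps most likely to fail**

Step 2 (proposed new method). The acylation may take the α-carbon or the oxygen of the dienolate, acid chloride 4 may be lost as a vinylketene under the base, or ring closure at the gem-dimethyl terminus may be slow enough for 5 to isomerise into conjugation first. Fallback with known chemistry: it sets out from 4, which Me2CuLi converts into mesityl oxide F1 (also purchasable). The classical Michael/aldol annulation of F1 with methyl acetoacetate (ZnCl2, toluene, reflux, water separator) then gives keto ester 6, where the route is rejoined. This fallback makes C6'–C1' and C4'=C5' instead of the two bonds of step 2.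

Step 6. Vinylogous β-elimination of silanolate from dienolate 10 may give a safranal-type trienal, or sulfonylation may fix the oxygen on the side of the C2 methyl. Fallback: it sets out from aldehyde 9 and replaces enolate trapping by addition and dehydration. Purchased (E)-3-iodo-2-methylprop-2-en-1-ol is pivaloylated to (E)-3-iodo-2-methylprop-2-enyl pivalate F2. Nozaki–Hiyama–Kishi addition of F2 to 9 (CrCl2, NiCl2 cat., DMF) gives the C7' carbinol F3. Dehydration toward the ring hydrogen with Martin sulfurane gives the triene pivalate F4 under conjugative control. i-Bu2AlH removes the pivalate and the route is rejoined at alcohol 15.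

Step 10. Kinetic deprotonation at the C2 methyl group would give the cross-conjugated enolate and an exocyclic-methylene triflate instead of the ring CH2 product, and the aldehyde may self-condense under alkoxide. Fallback: it sets out from safranal 18. Nozaki–Hiyama–Kishi addition of pivalate F2 to 18 gives the carbinol F5. Acid-catalysed 1,6-dehydration (TsOH cat., toluene), with loss of the hydroxyl and of a ring C5 hydrogen through the pentadienyl cation as in the anhydroretinol-type dehydration, gives the tetraene pivalate F6. i-Bu2AlH returns alcohol 21, where the route is rejoined.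

**Further compounds**
F1 | step 2 | mesityl oxide (4-methylpent-3-en-2-one) | CC(=O)C=C(C)C
F2 | step 6 | (E)-3-iodo-2-methylprop-2-enyl pivalate | CC(C)(C)C(=O)OC/C(C)=C/I
F3 | step 6 | (E)-4-[(4S)-4-(tert-butyldimethylsilyloxy)-2,6,6-trimethylcyclohex-2-en-1-yl]-4-hydroxy-2-methylbut-2-enyl pivalate | CC(C)(C)C(=O)OC/C(C)=C/C(O)C1C(C)=C[C@@H](O[Si](C)(C)C(C)(C)C)CC1(C)C
F4 | step 6 | pivalate of 15 | CC(C)(C)C(=O)OC/C(C)=C/C=C1/C(C)=C[C@@H](O[Si](C)(C)C(C)(C)C)CC1(C)C
F5 | step 10 | (E)-4-hydroxy-2-methyl-4-(2,6,6-trimethylcyclohexa-1,3-dien-1-yl)but-2-enyl pivalate | CC(C)(C)C(=O)OC/C(C)=C/C(O)C1=C(C)C=CCC1(C)C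
F6 | step 10 | pivalate of 21 | CC(C)(C)C(=O)OC/C(C)=C/C=C1/C(C)=CC=CC1(C)C
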